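**Retrosynthetic overview**

- The target is cut at the C9′=C10′ alkene of the side chain into an aldehyde acid and diethyl cinnamylphosphonate. The aldehyde acid comes from a 1,2-dioxolane that carries a 2-(triethylsilyloxy)ethyl arm (the future CH2CO2H) and a terminal vinyl group (the future CHO).
- Ring A (the 1,2-dioxolane O1–O2–C3–C4–C5, the only ring to be made) is opened into a triethylsilyl peroxyketal (O1–O2–C3 unit with CH3 and the arm) and (R)-2,4-dimethyldodeca-1,11-diene (C4=C5 unit). A stepwise formal [3+2] annulation forms the ring bond C3–C4, then O1–C5, and sets both quaternary centres.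
- Enabling feature: in ring A, C3 is a fully substituted, ketone-level carbon on O2 (a latent silylperoxycarbenium ion), and C5 is a tertiary, methyl-bearing carbon on O1 next to the ring CH2 (C4). C5 is therefore the cation formed when the CH2 terminus of an isopropenyl group attacks C3.
- The peroxyketal comes from 3-methylbut-3-en-1-ol (silylation, ozonolysis in methanol, O-silylation). The diene comes from deca-1,9-diene and methyl vinyl ketone (cross-metathesis, asymmetric conjugate methylation for the side-chain centre, methylenation).

Key step: step 7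

Assumption: the antipode of the ferrocenyl diphosphine (step 5) and of the chiral acid (step 7) that gives the configuration drawn is to be confirmed in a test run; both antipodes are accessible, so the route does not depend on the sense of induction being predicted correctly.

**Route**

Step 1
Reactants: 1 3-methylbut-3-en-1-ol
Product: 2 triethyl[(3-methylbut-3-en-1-yl)oxy]silane
Conditions: Et3SiCl, imidazole, CH2Cl2, 0 °C to rt
Reagents that add atoms: chlorotriethylsilane, CC[Si](Cl)(CC)CC
Why: O-silylation of a primary alcohol (silyl ether formation) masks the future carboxyl carbon as an ether that should survive ozone and carbocations and is cleaved and oxidised in one operation in step 8.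

Step 2
Reactants: 2 triethyl[(3-methylbut-3-en-1-yl)oxy]silane
Product: 4 [(3-hydroperoxy-3-methoxybutyl)oxy]triethylsilane (racemic), via carbonyl oxide 3 (not isolated)
Conditions: O3, MeOH/CH2Cl2 1:4, NaHCO3, −78 °C; N2 purge; concentration below rt
Reagents that add atoms: ozone, [O-][O+]=O; methanol, CO
Why: Ozonolysis in a participating solvent: Criegee fragmentation of the primary ozonide of a 1,1-disubstituted alkene should place the carbonyl oxide on the disubstituted carbon (formaldehyde being the other fragment) and methanol adds to it to give the α-methoxy hydroperoxide, whose new centre is racemic and is erased on ionisation in step 7.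

Step 3
Reactants: 4 [(3-hydroperoxy-3-methoxybutyl)oxy]triethylsilane
Product: 5 triethyl({2-methoxy-4-[(triethylsilyl)oxy]butan-2-yl}peroxy)silane (racemic)
Conditions: Et3SiCl, imidazole, DMF, 0 °C
Reagents that add atoms: chlorotriethylsilane, CC[Si](Cl)(CC)CC
Why: O-silylation of the acidic hydroperoxide OH with a chlorosilane and imidazole should give the triethylsilyl peroxyketal without ionising the ketal carbon.

Step 4
Reactants: 6 deca-1,9-diene (4 equiv); 7 but-3-en-2-one
Product: 8 (E)-dodeca-3,11-dien-2-one
Conditions: second-generation Hoveyda–Grubbs catalyst [RuCl2(H2IMes)(=CH-2-iPrOC6H4)] (2 mol %), CH2Cl2, 40 °C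
Reagents that add atoms: none
Why: Olefin cross-metathesis of a terminal alkene with an electron-poor vinyl ketone should give the (E)-enone under thermodynamic control, the excess of the cheap symmetrical diene (recovered by distillation) keeping the reaction to one chain end.

Step 5
Reactants: 8 (E)-dodeca-3,11-dien-2-one
Product: 10 (R)-4-methyldodec-11-en-2-one, via bromomagnesium enolate 9 (not isolated)
Conditions: MeMgBr, CuBr·SMe2 (5 mol %), (R)-1-[(S)-2-(diphenylphosphino)ferrocenyl]ethyldicyclohexylphosphine (JosiPhos, 6 mol %), t-BuOMe, −75 °C; then aq. NH4Cl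
Reagents that add atoms: methylmagnesium bromide, C[Mg]Br
Why: Copper-catalysed asymmetric conjugate addition of a Grignard reagent to an acyclic enone should set the (R)-methyl-bearing centre by ligand-controlled delivery of methyl to one enantioface of the β-carbon, the terminal alkene being inert.

Step 6
Reactants: 10 (R)-4-methyldodec-11-en-2-one
Product: 11 (R)-2,4-dimethyldodeca-1,11-diene
Conditions: Ph3PCH3Br, KOtBu, THF, 0 °C to rt
Reagents that add atoms: methyltriphenylphosphonium bromide, C[P+](c1ccccc1)(c1ccccc1)c1ccccc1.[Br-]
Why: Wittig methylenation of the methyl ketone should give the 1,1-disubstituted alkene, and the stereocentre cannot epimerise because it is β, not α, to the carbonyl group.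

Step 7
Reactants: 5 triethyl({2-methoxy-4-[(triethylsilyl)oxy]butan-2-yl}peroxy)silane (1.5 equiv); 11 (R)-2,4-dimethyldodeca-1,11-diene
Product: 14 (3S,5R)-3,5-dimethyl-5-[(2R)-2-methyldec-9-en-1-yl]-3-[2-(triethylsilyloxy)ethyl]-1,2-dioxolane, via silylperoxycarbenium ion 12 (not isolated), via tertiary carbocation 13 (not isolated)
Conditions: chiral imidodiphosphorimidate acid HN[P(=NSO2CF3)(BINOL*)]2 (IDPi; BINOL* = 3,3′-bis[3,5-bis(trifluoromethyl)phenyl]-1,1′-binaphthalene-2,2′-diolate, aryl groups open to tuning; 3 mol %), toluene/CH2Cl2, −78 °C
Reagents that add atoms: none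
Why: Proposed new method: the chiral acid (as its N-silylated, silylium-donor form after the first turnover) removes methoxide from 5 as Et3SiOMe to give silylperoxycarbenium ion 12 as a contact ion pair with the confined chiral anion, the CH2 terminus of the 1,1-disubstituted alkene of 11 attacks the carbenium carbon (C3–C4 bond) to give tertiary cation 13, and the silylated distal peroxide oxygen captures C5 with release of Et3Si+, which returns to the anion and carries the chain. The closest known reaction types are the SnCl4-promoted annulation of triethylsilyl peroxyketals with alkenes to 1,2-dioxolanes, which establishes the bond-forming sequence but gives no absolute control, and silylium-based asymmetric counteranion-directed additions of simple olefins and silyl nucleophiles to oxocarbenium ions, which show that such ion pairs can be face-selective. Ring A closes in a stepwise formal [3+2] annulation, the ring-closing event being a five-membered O–C bond formation by O1 onto the planar C5 cation. The C3 centre is set by the anion, which must distinguish the methyl group from the bulky 2-(triethylsilyloxy)ethyl arm on the two faces of the C=O+ unit; the C5 centre is set in the ring closure, where the envelope transition state with the two larger groups (arm on C3, 2-methyldecenyl on C5) pseudo-equatorial leads to the cis-dimethyl ring, a preference that the chiral pocket should reinforce and that should override the remote side-chain centre. The step needs chemoselectivity for the 1,1-disubstituted over the monosubstituted alkene (tertiary against secondary cation), Markovnikov regiochemistry, and ionisation by loss of methoxide instead of silylperoxide, all of which the substrates should secure, the more basic methoxy oxygen being the one that is silylated.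

Step 8
Reactants: 14 (3S,5R)-3,5-dimethyl-5-[(2R)-2-methyldec-9-en-1-yl]-3-[2-(triethylsilyloxy)ethyl]-1,2-dioxolane
Product: 17 2-[(3R,5R)-3,5-dimethyl-5-[(2R)-2-methyldec-9-en-1-yl]-1,2-dioxolan-3-yl]acetic acid, via primary alcohol 15 (not isolated), via aldehyde 16 (not isolated)
Conditions: CrO3, H2SO4, H2O, acetone, 0 °C
Reagents that add atoms: water, O
Why: Jones oxidation: the aqueous acid should cleave the primary triethylsilyl ether and hexavalent chromium should oxidise the alcohol through the aldehyde hydrate to the acid, conditions that a fully substituted dialkyl peroxide and an isolated terminal alkene are expected to tolerate (the C3 descriptor changes from S to R only because the arm gains priority).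

Step 9
Reactants: 17 2-[(3R,5R)-3,5-dimethyl-5-[(2R)-2-methyldec-9-en-1-yl]-1,2-dioxolan-3-yl]acetic acid
Product: 19 2-[(3R,5R)-3,5-dimethyl-5-[(2R)-2-methyl-9-oxononyl]-1,2-dioxolan-3-yl]acetic acid, via secondary ozonide 18 (not isolated)
Conditions: O3, CH2Cl2, −78 °C; then Me2S, −78 °C to rt
Reagents that add atoms: ozone, [O-][O+]=O
Why: Ozonolysis with reductive work-up should cleave the only remaining alkene to the aldehyde, dimethyl sulfide reducing the ozonide but not the hindered dialkyl peroxide of ring A.

Step 10
Reactants: 19 2-[(3R,5R)-3,5-dimethyl-5-[(2R)-2-methyl-9-oxononyl]-1,2-dioxolan-3-yl]acetic acid; 20 diethyl [(2E)-3-phenylprop-2-en-1-yl]phosphonate (2.5 equiv)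
Product: 22 2-[(3R,5R)-3,5-dimethyl-5-[(2R,9E,11E)-2-methyl-12-phenyldodeca-9,11-dien-1-yl]-1,2-dioxolan-3-yl]acetic acid (target), via sodium phosphonate carbanion 21 (not isolated)
Conditions: 20, NaN(SiMe3)2 (2.4 equiv), THF, −78 °C; then 19, −78 °C to rt; dilute HCl work-up
Reagents that add atoms: none
Why: Horner–Wadsworth–Emmons olefination with an allylic phosphonate anion in excess (the first equivalent is consumed by the carboxylic acid, whose carboxylate is then inert) should form the new disubstituted alkene with (E) geometry through the thermodynamically controlled elimination, the (E)-styryl bond being carried in by the reagent.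

**Compound list**

1 | 3-methylbut-3-en-1-ol | C=C(C)CCO | starting material
2 | triethyl[(3-methylbut-3-en-1-yl)oxy]silane | C=C(C)CCO[Si](CC)(CC)CC | intermediate
3 | 4-(triethylsilyloxy)butan-2-one O-oxide (carbonyl oxide, not isolated) | CC(CCO[Si](CC)(CC)CC)=[O+][O-] | intermediate
4 | [(3-hydroperoxy-3-methoxybutyl)oxy]triethylsilane (racemic) | CC(OC)(OO)CCO[Si](CC)(CC)CC | intermediate
5 | triethyl({2-methoxy-4-[(triethylsilyl)oxy]butan-2-yl}peroxy)silane (racemic) | CC(OC)(CCO[Si](CC)(CC)CC)OO[Si](CC)(CC)CC | intermediate
6 | deca-1,9-diene | C=CCCCCCCC=C | starting material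
7 | but-3-en-2-one (methyl vinyl ketone) | CC(=O)C=C | starting material
8 | (E)-dodeca-3,11-dien-2-one | CC(=O)/C=C/CCCCCCC=C | intermediate
9 | bromomagnesium (R)-4-methyldodeca-2,11-dien-2-olate (enolate, not isolated) | C[C@H](CCCCCCC=C)C=C(C)O[Mg]Br | intermediate
10 | (R)-4-methyldodec-11-en-2-one | C[C@H](CCCCCCC=C)CC(C)=O | intermediate
11 | (R)-2,4-dimethyldodeca-1,11-diene | C[C@H](CCCCCCC=C)CC(C)=C | intermediate
12 | triethylsilylperoxycarbenium ion of 4-(triethylsilyloxy)butan-2-one (not isolated) | CC(CCO[Si](CC)(CC)CC)=[O+]O[Si](CC)(CC)CC | intermediate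
13 | open-chain tertiary carbocation at C5 carrying the C3 triethylsilylperoxy group (not isolated) | C[C@H](CCCCCCC=C)C[C+](C)C[C@](C)(CCO[Si](CC)(CC)CC)OO[Si](CC)(CC)CC | intermediate
14 | (3S,5R)-3,5-dimethyl-5-[(2R)-2-methyldec-9-en-1-yl]-3-[2-(triethylsilyloxy)ethyl]-1,2-dioxolane | C[C@H](CCCCCCC=C)C[C@]1(C)C[C@](C)(CCO[Si](CC)(CC)CC)OO1 | intermediate
15 | 2-[(3S,5R)-3,5-dimethyl-5-[(2R)-2-methyldec-9-en-1-yl]-1,2-dioxolan-3-yl]ethanol (not isolated) | C[C@H](CCCCCCC=C)C[C@]1(C)C[C@](C)(CCO)OO1 | intermediate
16 | 2-[(3R,5R)-3,5-dimethyl-5-[(2R)-2-methyldec-9-en-1-yl]-1,2-dioxolan-3-yl]acetaldehyde (not isolated) | C[C@H](CCCCCCC=C)C[C@]1(C)C[C@](C)(CC=O)OO1 | intermediate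
17 | 2-[(3R,5R)-3,5-dimethyl-5-[(2R)-2-methyldec-9-en-1-yl]-1,2-dioxolan-3-yl]acetic acid | C[C@H](CCCCCCC=C)C[C@]1(C)C[C@](C)(CC(=O)O)OO1 | intermediate
18 | secondary ozonide (1,2,4-trioxolane) of the terminal alkene of 17 (not isolated) | C[C@H](CCCCCCC1OCOO1)C[C@]1(C)C[C@](C)(CC(=O)O)OO1 | intermediate
19 | 2-[(3R,5R)-3,5-dimethyl-5-[(2R)-2-methyl-9-oxononyl]-1,2-dioxolan-3-yl]acetic acid | C[C@H](CCCCCCC=O)C[C@]1(C)C[C@](C)(CC(=O)O)OO1 | intermediate
20 | diethyl [(2E)-3-phenylprop-2-en-1-yl]phosphonate | CCOP(=O)(OCC)C/C=C/c1ccccc1 | starting material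
21 | sodium salt of the α-carbanion of 20 (not isolated) | CCOP(=O)(OCC)[CH-]/C=C/c1ccccc1.[Na+] | intermediate
22 | 2-[(3R,5R)-3,5-dimethyl-5-[(2R,9E,11E)-2-methyl-12-phenyldodeca-9,11-dien-1-yl]-1,2-dioxolan-3-yl]acetic acid | C[C@H](CCCCCC/C=C/C=C/c1ccccc1)C[C@]1(C)C[C@](C)(CC(=O)O)OO1 | target

**Summary**

Total step count: 10.
Longest linear sequence: 7 steps (steps 4, 5, 6, 7, 8, 9, 10 from deca-1,9-diene; the branch from 3-methylbut-3-en-1-ol through steps 1, 2, 3, 7, 8, 9, 10 is equally long).

**The three steps most likely to fail**

1. Step 7 (proposed new method). What may go wrong: insufficient discrimination of the two faces of the silylperoxycarbenium ion in the chiral ion pair, leakage between cis and trans ring closure at C5, or proton loss from the tertiary cation in place of ring closure. Fallback, known chemistry: setting out from 5 and 11, the established achiral protocol (stoichiometric tin tetrachloride SnCl4, CH2Cl2, −78 °C) should form the same constitution without absolute control. It should give 14 together with the (3R,5S) cis diastereomer F1, the (3R,5R) trans diastereomer F2 and the (3S,5S) trans diastereomer F3. Stereocontrol is then replaced by physical separation: the trans isomers are removed on silica, and 14 is separated from F1 by preparative HPLC on a chiral stationary phase. The route is rejoined at 14.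

2. Step 10. What may go wrong: γ-attack of the ambident allylic phosphonate anion, incomplete (E)-selectivity in the new double bond, or base-induced opening of the β-peroxy carboxylate. Fallback: setting out from 17 (step 9 is bypassed), olefin cross-metathesis with (E)-buta-1,3-dien-1-ylbenzene (3 equiv) and the second-generation Hoveyda–Grubbs catalyst in CH2Cl2 at 40 °C should join the terminal alkene to the terminal double bond of the diene under neutral conditions. It arrives directly at 22; no compound outside the list is made (F0).

3. Step 5. What may go wrong: incomplete enantioface control in the methyl transfer (uncatalysed background 1,4- or 1,2-addition of MeMgBr), which would surface later as a remote diastereomer that is very hard to remove. Fallback: setting out from 6, cross-metathesis with commercial (S)-3-acryloyl-4-phenyloxazolidin-2-one (second-generation Hoveyda–Grubbs catalyst, CH2Cl2, 40 °C) should give (S)-3-[(E)-undeca-2,10-dienoyl]-4-phenyloxazolidin-2-one F4. Auxiliary-controlled conjugate addition (MeMgBr, CuBr·SMe2, THF/Me2S, −40 °C; chelated syn-s-cis imide, methyl delivered anti to the phenyl group) should give (S)-3-[(R)-3-methylundec-10-enoyl]-4-phenyloxazolidin-2-one F5, whose minor diastereomer can be removed by crystallisation or chromatography. Transamidation with MeNH(OMe)·HCl and AlMe3 should give (R)-N-methoxy-N,3-dimethylundec-10-enamide F6, and addition of MeMgBr (THF, 0 °C) returns the route to 10.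

Further compounds
F1 | step 7 | (3R,5S)-3,5-dimethyl-5-[(2R)-2-methyldec-9-en-1-yl]-3-[2-(triethylsilyloxy)ethyl]-1,2-dioxolane | C[C@H](CCCCCCC=C)C[C@@]1(C)C[C@@](C)(CCO[Si](CC)(CC)CC)OO1
F2 | step 7 | (3R,5R)-3,5-dimethyl-5-[(2R)-2-methyldec-9-en-1-yl]-3-[2-(triethylsilyloxy)ethyl]-1,2-dioxolane | C[C@H](CCCCCCC=C)C[C@]1(C)C[C@@](C)(CCO[Si](CC)(CC)CC)OO1
F3 | step 7 | (3S,5S)-3,5-dimethyl-5-[(2R)-2-methyldec-9-en-1-yl]-3-[2-(triethylsilyloxy)ethyl]-1,2-dioxolane | C[C@H](CCCCCCC=C)C[C@@]1(C)C[C@](C)(CCO[Si](CC)(CC)CC)OO1
F0 | step 10 | none | none
F4 | step 5 | (S)-3-[(E)-undeca-2,10-dienoyl]-4-phenyloxazolidin-2-one | C=CCCCCCC/C=C/C(=O)N1[C@@H](c2ccccc2)COC1=O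
F5 | step 5 | (S)-3-[(R)-3-methylundec-10-enoyl]-4-phenyloxazolidin-2-one | C[C@H](CCCCCCC=C)CC(=O)N1[C@@H](c2ccccc2)COC1=O
F6 | step 5 | (R)-N-methoxy-N,3-dimethylundec-10-enamide | C[C@H](CCCCCCC=C)CC(=O)N(C)OC
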